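**Retrosynthetic overview**
1. Target ⇐ crotonylation of the C8 hydroxyl and removal of the C15 silyl ether from a macrocyclic alcohol.
2. Macrocycle (last ring; C7–C8 bond, both stereocentres, exocyclic methylene) ⇐ intramolecular Barbier-type allylation: a 3-(bromomethyl)butenolide becomes an allylchromium whose butenolide β-carbon, normally an acceptor, attacks the C8 aldehyde as a homoenolate-type donor.
3. Butenolide (third ring) ⇐ ring-closing metathesis of a 2-(bromomethyl)acrylate on the C6 carbinol; C8 aldehyde ⇐ cleavage of a prenyl group.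
4. 3(2H)-Furanone (second ring) ⇐ 5-endo-dig oxa-Michael closure of an α'-hydroxy ynone ⇐ enyne acetylide + prenylated Seebach dioxolanone (first, temporary ring; C10 from L-lactic acid).
5. Enyne ⇐ Sonogashira coupling of a Z-vinyl iodide ⇐ hydroalumination/iodination of the propargylic alcohol from asymmetric alkynylation of crotonaldehyde (C6).

Assumption: the identifier is taken to mean exactly the given SMILES, which is (4Z,6S,7S,8R,10R). Atoms are labelled C1–C15 in germacranolide numbering: C1 ketone, C2=C3 furanone alkene, C4=C5 with C15H2OH on C4, C6 lactone carbinol, C7, C8 ester carbinol, C9, C10 quaternary carbon with methyl C14, C11=C13 methylene, C12 lactone carbonyl. Plain numbers are compounds.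

**Step 1**
Reactants: 1 (S)-lactic acid; 2 pivalaldehyde
Product: 3 (2S,5S)-2-tert-butyl-5-methyl-1,3-dioxolan-4-one
Conditions: TsOH·H2O (cat.), H2SO4 (cat.), pentane, reflux, Dean–Stark; recrystallise (pentane, −78 °C)
Reagents that add atoms: none
Why: Acid-catalysed acetalisation (Seebach self-regeneration of stereocentres) gives mainly the cis dioxolanone, which crystallises pure, so the acetal centre (S) is set under control of the lactate centre.

**Step 2**
Reactants: 3 (2S,5S)-2-tert-butyl-5-methyl-1,3-dioxolan-4-one; 4 prenyl bromide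
Product: 6 (2S,5R)-2-tert-butyl-5-methyl-5-(3-methylbut-2-en-1-yl)-1,3-dioxolan-4-one, via lithium enolate 5 (not isolated)
Conditions: LiN(i-Pr)2, THF, −78 °C; then 4, −78 → −30 °C
Reagents that add atoms: none
Why: Seebach enolate alkylation: the planar enolate keeps only the acetal centre and prenyl bromide enters anti to the tert-butyl group, so the quaternary centre (later C10) is formed as R with overall retention.

**Step 3**
Reactants: 7 tert-butyldimethyl(prop-2-yn-1-yloxy)silane; 8 (E)-but-2-enal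
Product: 10 (4R,5E)-1-[(tert-butyldimethylsilyl)oxy]hept-5-en-2-yn-4-ol, via alkynyl(methyl)zinc 9 (not isolated)
Conditions: Me2Zn, ProPhenol (10 mol%, the antipode that gives Si-face addition), Ph3P=O (20 mol%), toluene, 0 °C; aq NH4Cl
Reagents that add atoms: none
Why: Zinc–ProPhenol (Trost) asymmetric alkynylation delivers the alkynyl group to the Si face of the enal carbonyl, which sets the carbinol centre (later C6) as R; the sense is checked by Mosher ester analysis.

**Step 4**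
Reactants: 10 (4R,5E)-1-[(tert-butyldimethylsilyl)oxy]hept-5-en-2-yn-4-ol
Product: 12 (2Z,4R,5E)-1-[(tert-butyldimethylsilyl)oxy]-2-iodohepta-2,5-dien-4-ol, via cyclic vinylalanate 11 (not isolated)
Conditions: NaAlH2(OCH2CH2OMe)2, THF, 0 °C → rt; EtOAc; then I2, −78 → 0 °C; aq KNaC4H4O6
Reagents that add atoms: iodine, II
Why: Hydroxyl-directed trans-hydroalumination (Corey-type reduction/iodination of a propargylic alcohol) puts aluminium on the distal alkyne carbon in a five-membered alanate, and iododealumination with retention gives the vinyl iodide with iodine cis to the carbinol carbon, which fixes the C4=C5 geometry of the target.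

**Step 5**
Reactants: 12 (2Z,4R,5E)-1-[(tert-butyldimethylsilyl)oxy]-2-iodohepta-2,5-dien-4-ol
Product: 13 (2Z,4R,5E)-1-[(tert-butyldimethylsilyl)oxy]-2-iodo-4-[(triethylsilyl)oxy]hepta-2,5-diene
Conditions: Et3SiCl, imidazole, CH2Cl2, 0 °C
Reagents that add atoms: chlorotriethylsilane, CC[Si](CC)(CC)Cl
Why: Standard silylation; the C6 oxygen must be masked because a free (Z)-enynol would later add to the ynone and give a furan.

**Step 6**
Reactants: 13 (2Z,4R,5E)-1-[(tert-butyldimethylsilyl)oxy]-2-iodo-4-[(triethylsilyl)oxy]hepta-2,5-diene; 14 ethynyltrimethylsilane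
Product: 16 (2E,4R,5E)-1-[(tert-butyldimethylsilyl)oxy]-2-ethynyl-4-[(triethylsilyl)oxy]hepta-2,5-diene, via silylated enyne 15 (not isolated)
Conditions: Pd(PPh3)2Cl2 (3 mol%), CuI (6 mol%), Et3N, THF, rt; then K2CO3 (0.2 equiv), MeOH, rt
Reagents that add atoms: none
Why: Sonogashira coupling proceeds with retention of alkene geometry, and carbonate/methanol then cleaves only the alkynyl C–Si bond (the CIP label changes from Z to E, the geometry does not).

**Step 7**
Reactants: 16 (2E,4R,5E)-1-[(tert-butyldimethylsilyl)oxy]-2-ethynyl-4-[(triethylsilyl)oxy]hepta-2,5-diene; 6 (2S,5R)-2-tert-butyl-5-methyl-5-(3-methylbut-2-en-1-yl)-1,3-dioxolan-4-one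
Product: 18 (5R,9E,11R,12E)-9-{[(tert-butyldimethylsilyl)oxy]methyl}-5-hydroxy-2,5-dimethyl-11-[(triethylsilyl)oxy]tetradeca-2,9,12-trien-7-yn-6-one, via lithium acetylide 17 (not isolated)
Conditions: n-BuLi, THF, −78 °C; then 6, −78 → −40 °C; sat. aq NH4Cl, −78 °C → rt
Reagents that add atoms: none
Why: Acylation of a lithium acetylide by the activated acylal ester; the tetrahedral adduct persists at low temperature and collapses on work-up with loss of pivalaldehyde, giving the α'-hydroxy ynone without touching the quaternary centre.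

**Step 8**
Reactants: 18 (5R,9E,11R,12E)-9-{[(tert-butyldimethylsilyl)oxy]methyl}-5-hydroxy-2,5-dimethyl-11-[(triethylsilyl)oxy]tetradeca-2,9,12-trien-7-yn-6-one
Product: 20 (2R)-5-[(2Z,4R,5E)-1-[(tert-butyldimethylsilyl)oxy]-4-hydroxyhepta-2,5-dien-2-yl]-2-methyl-2-(3-methylbut-2-en-1-yl)furan-3(2H)-one, via silyl-protected furanone 19 (not isolated)
Conditions: K2CO3 (0.3 equiv), MeOH, 0 °C → rt; then pyridinium p-toluenesulfonate (1 equiv), 0 °C
Reagents that add atoms: none
Why: Base-mediated 5-endo-dig oxa-Michael addition of the tertiary hydroxyl to the ynone gives the 3(2H)-furanone, and mild acid methanolysis then removes the secondary triethylsilyl ether faster than the primary tert-butyldimethylsilyl ether.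

**Step 9**
Reactants: 20 (2R)-5-[(2Z,4R,5E)-1-[(tert-butyldimethylsilyl)oxy]-4-hydroxyhepta-2,5-dien-2-yl]-2-methyl-2-(3-methylbut-2-en-1-yl)furan-3(2H)-one; 21 2-(bromomethyl)acrylic acid
Product: 22 (2Z,4R,5E)-1-[(tert-butyldimethylsilyl)oxy]-2-[(5R)-5-methyl-5-(3-methylbut-2-en-1-yl)-4-oxo-4,5-dihydrofuran-2-yl]hepta-2,5-dien-4-yl 2-(bromomethyl)prop-2-enoate
Conditions: DCC, DMAP (10 mol%), CH2Cl2, −20 → 0 °C
Reagents that add atoms: none
Why: Steglich esterification acylates the only free hydroxyl with retention at C6; low temperature and little DMAP limit attack on the allylic bromide.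

**Step 10**
Reactants: 22 (2Z,4R,5E)-1-[(tert-butyldimethylsilyl)oxy]-2-[(5R)-5-methyl-5-(3-methylbut-2-en-1-yl)-4-oxo-4,5-dihydrofuran-2-yl]hepta-2,5-dien-4-yl 2-(bromomethyl)prop-2-enoate
Product: 23 (5S)-3-(bromomethyl)-5-{(1Z)-3-[(tert-butyldimethylsilyl)oxy]-2-[(5R)-5-methyl-5-(3-methylbut-2-en-1-yl)-4-oxo-4,5-dihydrofuran-2-yl]prop-1-en-1-yl}furan-2(5H)-one
Conditions: second-generation Grubbs catalyst (10 mol%), CH2Cl2 (5 mM), 40 °C
Reagents that add atoms: none
Why: Ring-closing metathesis between the propenyl group and the 1,1-disubstituted acrylate forms the five-membered butenolide with loss of propene, while the trisubstituted prenyl alkene and the conjugated alkenes are too hindered or electron-poor to compete (C6 is untouched; its label becomes S only through CIP priorities).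

**Step 11**
Reactants: 23 (5S)-3-(bromomethyl)-5-{(1Z)-3-[(tert-butyldimethylsilyl)oxy]-2-[(5R)-5-methyl-5-(3-methylbut-2-en-1-yl)-4-oxo-4,5-dihydrofuran-2-yl]prop-1-en-1-yl}furan-2(5H)-one
Product: 24 2-[(2R)-5-{(1Z)-1-[(2S)-4-(bromomethyl)-5-oxo-2,5-dihydrofuran-2-yl]-3-[(tert-butyldimethylsilyl)oxy]prop-1-en-2-yl}-2-methyl-3-oxo-2,3-dihydrofuran-2-yl]acetaldehyde
Conditions: OsO4 (2 mol%), NaIO4 (4 equiv), 2,6-lutidine, 1,4-dioxane/H2O 3:1, rt; used crude
Reagents that add atoms: sodium periodate, [Na+].[O-]I(=O)(=O)=O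
Why: Lemieux–Johnson oxidative cleavage: electrophilic OsO4 selects the only electron-rich, unconjugated alkene (prenyl) and periodate cleaves the diol to the C8 aldehyde under near-neutral conditions that spare the allylic bromide and the base-sensitive butenolide.

**Step 12**
Reactants: 24 2-[(2R)-5-{(1Z)-1-[(2S)-4-(bromomethyl)-5-oxo-2,5-dihydrofuran-2-yl]-3-[(tert-butyldimethylsilyl)oxy]prop-1-en-2-yl}-2-methyl-3-oxo-2,3-dihydrofuran-2-yl]acetaldehyde
Product: 26 macrocyclic alcohol (6S,7S,8R,10R; target skeleton in which C8 carries a free OH and C15 a tert-butyldimethylsilyl ether), via allylchromium dichloride 25 (not isolated)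
Conditions: CrCl2 (8 equiv), THF/DMF 4:1, rt, syringe-pump addition (2 mM final); aq NH4Cl
Reagents that add atoms: none
Why: Intramolecular Barbier/Nozaki–Hiyama allylation: divalent chromium turns the bromomethylbutenolide into an allylchromium that attacks the aldehyde through its ring β-carbon (C7) in a chair Zimmerman–Traxler transition state; attack anti to the C6 substituent gives the trans-fused lactone (C7 S), the ring-fixed E-type allyl geometry gives the anti C7/C8 relationship (C8 R), and the exocyclic methylene appears in the same event.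

**Step 13**
Reactants: 26 macrocyclic alcohol; 27 (E)-crotonic anhydride
Product: 28 C15-O-tert-butyldimethylsilyl ether of the target
Conditions: 27, pyridine, DMAP (20 mol%), CH2Cl2, 0 °C → rt
Reagents that add atoms: none
Why: DMAP-catalysed acylation of the only free (secondary) hydroxyl; the anhydride with pyridine avoids the ketene pathway that would deconjugate the crotonate.

**Step 14**
Reactants: 28 C15-O-tert-butyldimethylsilyl ether of the target
Product: 29 target (4Z,6S,7S,8R,10R)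
Conditions: HF·pyridine, pyridine, THF, 0 °C → rt
Reagents that add atoms: none
Why: Buffered fluoride desilylation removes the primary silyl ether without touching the crotonate, the α-methylene lactone or the furanone.

**Compound list**
1 | (S)-lactic acid | C[C@H](O)C(=O)O | starting material
2 | pivalaldehyde | CC(C)(C)C=O | starting material
3 | (2S,5S)-2-tert-butyl-5-methyl-1,3-dioxolan-4-one (cis) | C[C@@H]1O[C@H](C(C)(C)C)OC1=O | intermediate
4 | prenyl bromide (1-bromo-3-methylbut-2-ene) | CC(C)=CCBr | starting material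
5 | lithium (2S)-2-tert-butyl-5-methyl-1,3-dioxol-4-olate (enolate of 3) | CC1=C([O-])O[C@@H](C(C)(C)C)O1.[Li+] | intermediate
6 | (2S,5R)-2-tert-butyl-5-methyl-5-(3-methylbut-2-en-1-yl)-1,3-dioxolan-4-one | C[C@]1(CC=C(C)C)O[C@H](C(C)(C)C)OC1=O | intermediate
7 | tert-butyldimethyl(prop-2-yn-1-yloxy)silane | C#CCO[Si](C)(C)C(C)(C)C | starting material
8 | (E)-but-2-enal (crotonaldehyde) | C/C=C/C=O | starting material
9 | methyl{3-[(tert-butyldimethylsilyl)oxy]prop-1-yn-1-yl}zinc | C[Zn]C#CCO[Si](C)(C)C(C)(C)C | intermediate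
10 | (4R,5E)-1-[(tert-butyldimethylsilyl)oxy]hept-5-en-2-yn-4-ol | O[C@H](/C=C/C)C#CCO[Si](C)(C)C(C)(C)C | intermediate
11 | cyclic sodium alkoxy(vinyl)alanate from 10 (five-membered O–Al–C4=C5–C6 ring; Al also carries two 2-methoxyethoxy groups) | [Na+].COCCO[Al-]1(OCCOC)O[C@H](/C=C/C)C=C1CO[Si](C)(C)C(C)(C)C | intermediate
12 | (2Z,4R,5E)-1-[(tert-butyldimethylsilyl)oxy]-2-iodohepta-2,5-dien-4-ol | O[C@H](/C=C/C)/C=C(\I)CO[Si](C)(C)C(C)(C)C | intermediate
13 | (2Z,4R,5E)-1-[(tert-butyldimethylsilyl)oxy]-2-iodo-4-[(triethylsilyl)oxy]hepta-2,5-diene | CC[Si](CC)(CC)O[C@H](/C=C/C)/C=C(\I)CO[Si](C)(C)C(C)(C)C | intermediate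
14 | ethynyltrimethylsilane | C#C[Si](C)(C)C | starting material
15 | (2E,4R,5E)-1-[(tert-butyldimethylsilyl)oxy]-4-[(triethylsilyl)oxy]-2-[(trimethylsilyl)ethynyl]hepta-2,5-diene | CC[Si](CC)(CC)O[C@H](/C=C/C)/C=C(\C#C[Si](C)(C)C)CO[Si](C)(C)C(C)(C)C | intermediate
16 | (2E,4R,5E)-1-[(tert-butyldimethylsilyl)oxy]-2-ethynyl-4-[(triethylsilyl)oxy]hepta-2,5-diene | CC[Si](CC)(CC)O[C@H](/C=C/C)/C=C(\C#C)CO[Si](C)(C)C(C)(C)C | intermediate
17 | lithium acetylide of 16 | CC[Si](CC)(CC)O[C@H](/C=C/C)/C=C(\C#C[Li])CO[Si](C)(C)C(C)(C)C | intermediate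
18 | (5R,9E,11R,12E)-9-{[(tert-butyldimethylsilyl)oxy]methyl}-5-hydroxy-2,5-dimethyl-11-[(triethylsilyl)oxy]tetradeca-2,9,12-trien-7-yn-6-one | CC[Si](CC)(CC)O[C@H](/C=C/C)/C=C(\C#CC(=O)[C@@](C)(CC=C(C)C)O)CO[Si](C)(C)C(C)(C)C | intermediate
19 | (2R)-5-[(2Z,4R,5E)-1-[(tert-butyldimethylsilyl)oxy]-4-[(triethylsilyl)oxy]hepta-2,5-dien-2-yl]-2-methyl-2-(3-methylbut-2-en-1-yl)furan-3(2H)-one | CC[Si](CC)(CC)O[C@H](/C=C/C)/C=C(\C1=CC(=O)[C@@](C)(CC=C(C)C)O1)CO[Si](C)(C)C(C)(C)C | intermediate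
20 | (2R)-5-[(2Z,4R,5E)-1-[(tert-butyldimethylsilyl)oxy]-4-hydroxyhepta-2,5-dien-2-yl]-2-methyl-2-(3-methylbut-2-en-1-yl)furan-3(2H)-one | O[C@H](/C=C/C)/C=C(\C1=CC(=O)[C@@](C)(CC=C(C)C)O1)CO[Si](C)(C)C(C)(C)C | intermediate
21 | 2-(bromomethyl)acrylic acid | C=C(CBr)C(=O)O | starting material
22 | (2Z,4R,5E)-1-[(tert-butyldimethylsilyl)oxy]-2-[(5R)-5-methyl-5-(3-methylbut-2-en-1-yl)-4-oxo-4,5-dihydrofuran-2-yl]hepta-2,5-dien-4-yl 2-(bromomethyl)prop-2-enoate | C=C(CBr)C(=O)O[C@H](/C=C/C)/C=C(\C1=CC(=O)[C@@](C)(CC=C(C)C)O1)CO[Si](C)(C)C(C)(C)C | intermediate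
23 | (5S)-3-(bromomethyl)-5-{(1Z)-3-[(tert-butyldimethylsilyl)oxy]-2-[(5R)-5-methyl-5-(3-methylbut-2-en-1-yl)-4-oxo-4,5-dihydrofuran-2-yl]prop-1-en-1-yl}furan-2(5H)-one | O=C1O[C@H](C=C1CBr)/C=C(\C1=CC(=O)[C@@](C)(CC=C(C)C)O1)CO[Si](C)(C)C(C)(C)C | intermediate
24 | 2-[(2R)-5-{(1Z)-1-[(2S)-4-(bromomethyl)-5-oxo-2,5-dihydrofuran-2-yl]-3-[(tert-butyldimethylsilyl)oxy]prop-1-en-2-yl}-2-methyl-3-oxo-2,3-dihydrofuran-2-yl]acetaldehyde | O=C1O[C@H](C=C1CBr)/C=C(\C1=CC(=O)[C@@](C)(CC=O)O1)CO[Si](C)(C)C(C)(C)C | intermediate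
25 | allylchromium dichloride from 24 (CrCl2 on C13, trivalent chromium) | O=C1O[C@H](C=C1C[Cr](Cl)Cl)/C=C(\C1=CC(=O)[C@@](C)(CC=O)O1)CO[Si](C)(C)C(C)(C)C | intermediate
26 | macrocyclic alcohol (4Z,6S,7S,8R,10R): target skeleton with free C8–OH and C15–O–Si(t-Bu)Me2 | C=C1C(=O)O[C@H]2/C=C(/CO[Si](C)(C)C(C)(C)C)C3=CC(=O)[C@@](C)(C[C@@H](O)[C@H]12)O3 | intermediate
27 | (E)-crotonic anhydride | C/C=C/C(=O)OC(=O)/C=C/C | starting material
28 | C15-O-tert-butyldimethylsilyl ether of the target (4Z,6S,7S,8R,10R) | C=C1C(=O)O[C@H]2/C=C(/CO[Si](C)(C)C(C)(C)C)C3=CC(=O)[C@@](C)(C[C@@H](OC(=O)/C=C/C)[C@H]12)O3 | intermediate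
29 | target: (4Z,6S,7S,8R,10R)-8-[(E)-but-2-enoyloxy]-15-hydroxy-1-oxo-3,10-epoxygermacra-2,4,11(13)-trien-12,6-olide | C=C1C(=O)O[C@H]2/C=C(/CO)C3=CC(=O)[C@@](C)(C[C@@H](OC(=O)/C=C/C)[C@H]12)O3 | target

**Totals and risks**
Total: 14 steps. Longest linear sequence: 12 steps (7 and 8 → 29); the lactate branch (1 → 6, 2 steps) joins at step 7.

Most likely to fail, in this order:

Step 12 (ring closure). The tether may force the aldehyde onto the C7 face cis to C5, or out of the chair arrangement, or oligomers may form. The fallback makes the C7–C8 bond between two separate fragments, where attack anti to the C6 substituent is unopposed, and closes the ring at C3–C4 instead. It sets out from 12 and 6. Esterification of 12 with 21 (DCC, DMAP) gives the iodo ester F1, and ring-closing metathesis gives the iodo bromobutenolide F2. Addition of HC≡CMgBr to 6 gives the terminal hydroxy ynone F3, and OsO4/NaIO4 cleavage gives its aldehyde F4. Zn-mediated Barbier coupling of F2 and F4 (THF/aq NH4Cl) gives the open-chain adduct F5. Intramolecular Sonogashira coupling at high dilution gives the macrocyclic ynone F6, and K2CO3/MeOH closes the furanone to come back at 26.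

Step 10 (metathesis). The allylic bromide may degrade the ruthenium carbene or the hindered acrylate may stall. The fallback puts the bromide in after the ring is made and sets out from 20. Acryloyl chloride/i-Pr2NEt gives the acrylate F7. A DABCO-catalysed Morita–Baylis–Hillman reaction with aqueous formaldehyde gives the 2-(hydroxymethyl)acrylate F8. Ring-closing metathesis gives the 3-(hydroxymethyl)butenolide F9, and CBr4/PPh3 comes back at 23.

Step 7 (acylation). The hindered dioxolanone may react slowly or over-add on warming. The fallback changes the electrophile and sets out from 6. MeNH(OMe)·HCl/i-PrMgCl opens 6 to the Weinreb amide F10. Its hydroxyl is deprotonated with i-PrMgCl, and addition of acetylide 17 comes back at 18.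

**Further compounds**
F1 | step 12 | (2Z,4R,5E)-1-[(tert-butyldimethylsilyl)oxy]-2-iodohepta-2,5-dien-4-yl 2-(bromomethyl)prop-2-enoate | C=C(CBr)C(=O)O[C@H](/C=C/C)/C=C(\I)CO[Si](C)(C)C(C)(C)C
F2 | step 12 | (5R)-3-(bromomethyl)-5-{(1Z)-3-[(tert-butyldimethylsilyl)oxy]-2-iodoprop-1-en-1-yl}furan-2(5H)-one | O=C1O[C@H](C=C1CBr)/C=C(\I)CO[Si](C)(C)C(C)(C)C
F3 | step 12 | (4R)-4-hydroxy-4,7-dimethyloct-6-en-1-yn-3-one | C#CC(=O)[C@@](C)(CC=C(C)C)O
F4 | step 12 | (3R)-3-hydroxy-3-methyl-4-oxohex-5-ynal | C#CC(=O)[C@@](C)(CC=O)O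
F5 | step 12 | (4S,5R)-4-[(1R,3R)-1,3-dihydroxy-3-methyl-4-oxohex-5-yn-1-yl]-5-{(1Z)-3-[(tert-butyldimethylsilyl)oxy]-2-iodoprop-1-en-1-yl}-3-methylidenedihydrofuran-2(3H)-one | C#CC(=O)[C@](C)(O)C[C@@H](O)[C@@H]1C(=C)C(=O)O[C@H]1/C=C(\I)CO[Si](C)(C)C(C)(C)C
F6 | step 12 | macrocyclic ynone (6S,7S,8R,10R): 26 with the furanone opened to the C1 ketone, C2≡C3 alkyne and free C10–OH | C=C1C(=O)O[C@H]2/C=C(/CO[Si](C)(C)C(C)(C)C)C#CC(=O)[C@](C)(O)C[C@@H](O)[C@H]12
F7 | step 10 | (2Z,4R,5E)-1-[(tert-butyldimethylsilyl)oxy]-2-[(5R)-5-methyl-5-(3-methylbut-2-en-1-yl)-4-oxo-4,5-dihydrofuran-2-yl]hepta-2,5-dien-4-yl prop-2-enoate | C=CC(=O)O[C@H](/C=C/C)/C=C(\C1=CC(=O)[C@@](C)(CC=C(C)C)O1)CO[Si](C)(C)C(C)(C)C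
F8 | step 10 | (2Z,4R,5E)-1-[(tert-butyldimethylsilyl)oxy]-2-[(5R)-5-methyl-5-(3-methylbut-2-en-1-yl)-4-oxo-4,5-dihydrofuran-2-yl]hepta-2,5-dien-4-yl 2-(hydroxymethyl)prop-2-enoate | C=C(CO)C(=O)O[C@H](/C=C/C)/C=C(\C1=CC(=O)[C@@](C)(CC=C(C)C)O1)CO[Si](C)(C)C(C)(C)C
F9 | step 10 | (5S)-3-(hydroxymethyl)-5-{(1Z)-3-[(tert-butyldimethylsilyl)oxy]-2-[(5R)-5-methyl-5-(3-methylbut-2-en-1-yl)-4-oxo-4,5-dihydrofuran-2-yl]prop-1-en-1-yl}furan-2(5H)-one | O=C1O[C@H](C=C1CO)/C=C(\C1=CC(=O)[C@@](C)(CC=C(C)C)O1)CO[Si](C)(C)C(C)(C)C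
F10 | step 7 | (2R)-2-hydroxy-N-methoxy-N,2,5-trimethylhex-4-enamide | CON(C)C(=O)[C@@](C)(CC=C(C)C)O
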